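**Plan**

- Feature: the ten-membered ring is numbered C1 (allylic CHOAc), C2=C3(Me), C4, C5, C6=C7(CO2H), C8, C9 (CHOAc), C10 (CH-iPr). Both oxygens sit on the ring carbons next to C10, so taking them away leaves a ring acid with one stereocentre and a carboxylate handle.
- Retrosynthesis cuts, in order: the two O-acetyl bonds; C1-O and C9-O (back to C-H, two P450 hydroxylases); the ring at C6=C7 (intramolecular Horner-Wadsworth-Emmons); C7-C8 (phosphonoacetate alkylation); C4-C5 (copper-catalysed allylic coupling); C2=C3 (Still-Gennari).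
- Forward: (S)-limonene is hydrogenated and ozonised to the C2-C1-C10-C9-C8 keto aldehyde. Z-olefination, Baeyer-Villiger oxidation, reduction and double chlorination give a dichloride that is extended first at C4, then at C8.
- The only ring (ten-membered carbocycle) closes in step 10. Ester hydrolysis gives the deoxy acid, which is hydroxylated twice and then acetylated.
- Stereochemistry: C10 comes from (S)-limonene, the ring-cis C2=C3 from the Still-Gennari reagent, the ring-cis C6=C7 from the ring closure, and C1 and C9 from the active sites of the two enzymes.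

Key step: step 12

Assumption: the two hydroxylases of step 12 do not exist yet and are to be obtained by directed evolution of CYP102A1 as part of the work. The ring locants C1 to C10 of the target are used for every intermediate. (S)-Limonene is used at the enantiomeric purity supplied, and no later step can raise it.

Step 1
Reactants: 1 (S)-(-)-limonene
Product: 2 (4S)-1-methyl-4-(propan-2-yl)cyclohex-1-ene
Conditions: H2 (1 atm, stopped at 1.0 equiv), PtO2 (cat.), neat, 20 °C
Reagents that add atoms: none
Why: Heterogeneous hydrogenation over platinum should saturate the 1,1-disubstituted exocyclic alkene well before the trisubstituted ring alkene when hydrogen uptake is limited to one equivalent; the stereocentre is not touched.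

Step 2
Reactants: 2 (4S)-1-methyl-4-(propan-2-yl)cyclohex-1-ene
Product: 4 (3S)-6-oxo-3-(propan-2-yl)heptanal, via ozonide 3 (not isolated)
Conditions: O3, CH2Cl2, -78 °C; then Me2S, -78 to 20 °C
Reagents that add atoms: ozone, [O-][O+]=O
Why: Criegee ozonolysis (cycloaddition, cycloreversion, recombination to the 1,2,4-trioxolane) followed by reductive cleavage with Me2S should open the ring to the keto aldehyde, whose aldehyde carbon is C2 and whose stereocentre is C10.

Step 3
Reactants: 4 (3S)-6-oxo-3-(propan-2-yl)heptanal; 5 ethyl 2-[bis(2,2,2-trifluoroethoxy)phosphoryl]propanoate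
Product: 6 ethyl (2Z,5S)-2-methyl-8-oxo-5-(propan-2-yl)non-2-enoate
Conditions: 5, KN(SiMe3)2, 18-crown-6, THF, -78 °C; then 4, -78 °C
Reagents that add atoms: none
Why: Still-Gennari olefination: the potassium phosphonate adds to the aldehyde far faster than to the methyl ketone at -78 °C, and the electron-poor phosphonate collapses under kinetic control to the Z enoate, which places the ester carbon (C4) cis to C1.

Step 4
Reactants: 6 ethyl (2Z,5S)-2-methyl-8-oxo-5-(propan-2-yl)non-2-enoate
Product: 7 ethyl (2Z,5R)-7-(acetyloxy)-2-methyl-5-(propan-2-yl)hept-2-enoate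
Conditions: mCPBA (2.5 equiv), CF3CO2H (1 equiv), CH2Cl2, 0 to 20 °C, dark
Reagents that add atoms: 3-chloroperoxybenzoic acid, O=C(OO)c1cccc(Cl)c1
Why: Baeyer-Villiger oxidation: in the Criegee adduct of the methyl ketone the primary alkyl group (C8) should migrate in preference to methyl, while the electron-poor trisubstituted enoate resists epoxidation by the peracid. The descriptor at C10 changes from S to R only because the CIP priorities change.

Step 5
Reactants: 7 ethyl (2Z,5R)-7-(acetyloxy)-2-methyl-5-(propan-2-yl)hept-2-enoate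
Product: 8 (2Z,5R)-2-methyl-5-(propan-2-yl)hept-2-ene-1,7-diol
Conditions: iBu2AlH (5 equiv), CH2Cl2, -78 to 0 °C; aq. KNaC4H4O6 work-up
Reagents that add atoms: none
Why: Hydride reduction with iBu2AlH should take the conjugated ester to the Z allylic alcohol by 1,2-addition without touching the olefin geometry and cleave the acetate reductively in the same operation.

Step 6
Reactants: 8 (2Z,5R)-2-methyl-5-(propan-2-yl)hept-2-ene-1,7-diol
Product: 9 (2Z,5R)-1,7-dichloro-2-methyl-5-(propan-2-yl)hept-2-ene
Conditions: PPh3 (2.6 equiv), CCl4, MeCN, 20 to 60 °C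
Reagents that add atoms: carbon tetrachloride, ClC(Cl)(Cl)Cl
Why: Appel reaction: both primary alcohols should be displaced by chloride through their alkoxyphosphonium salts by SN2, which for a primary allylic alcohol proceeds without allylic transposition and with retention of the Z olefin.

Step 7
Reactants: 9 (2Z,5R)-1,7-dichloro-2-methyl-5-(propan-2-yl)hept-2-ene; 10 (1,3-dioxolan-2-ylmethyl)magnesium bromide
Product: 11 2-[(3Z,6R)-8-chloro-3-methyl-6-(propan-2-yl)oct-3-en-1-yl]-1,3-dioxolane
Conditions: 10 (commercial THF solution, 1.5 equiv), Li2CuCl4 (5 mol %), THF, -78 to 0 °C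
Reagents that add atoms: none
Why: Li2CuCl4-catalysed Grignard cross-coupling: the organocopper species formed in situ should substitute the allylic chloride at its α-carbon (C4) with retention of the Z olefin, while the unactivated primary alkyl chloride at C8 does not couple at this temperature.

Step 8
Reactants: 11 2-[(3Z,6R)-8-chloro-3-methyl-6-(propan-2-yl)oct-3-en-1-yl]-1,3-dioxolane; 12 triethyl phosphonoacetate
Product: 14 ethyl (5S,7Z)-2-(diethoxyphosphoryl)-10-(1,3-dioxolan-2-yl)-8-methyl-5-(propan-2-yl)dec-7-enoate, via iodide 13 (not isolated)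
Conditions: 12 (2 equiv), NaH (1.8 equiv), NaI (0.2 equiv), DMSO, 60 °C
Reagents that add atoms: sodium iodide, [Na+].[I-] (iodine stays only in 13)
Why: SN2 alkylation of the sodium phosphonoacetate carbanion after in-situ Finkelstein exchange of chloride for iodide; the excess of 12 should suppress dialkylation, and the new phosphonate carbon (C7) is formed as a mixture that is of no consequence.

Step 9
Reactants: 14 ethyl (5S,7Z)-2-(diethoxyphosphoryl)-10-(1,3-dioxolan-2-yl)-8-methyl-5-(propan-2-yl)dec-7-enoate
Product: 15 ethyl (5S,7Z)-2-(diethoxyphosphoryl)-8-methyl-11-oxo-5-(propan-2-yl)undec-7-enoate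
Conditions: 1 M aq. HCl, THF, 20 °C
Reagents that add atoms: water, O
Why: Acid-catalysed acetal hydrolysis through the oxocarbenium ion should release the C6 aldehyde; phosphonate, ester and the Z olefin are stable to dilute acid.

Step 10
Reactants: 15 ethyl (5S,7Z)-2-(diethoxyphosphoryl)-8-methyl-11-oxo-5-(propan-2-yl)undec-7-enoate
Product: 16 ethyl (1E,5Z,8S)-5-methyl-8-(propan-2-yl)cyclodeca-1,5-diene-1-carboxylate
Conditions: LiCl (5 equiv), DBU (3 equiv), MeCN, 15 added over 12 h to a final 2 mM, 40 °C
Reagents that add atoms: none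
Why: Intramolecular Horner-Wadsworth-Emmons olefination with LiCl and an amine base at high dilution: reversible addition of the lithium phosphonoenolate to the aldehyde and elimination should give the enoate with C5 and C8 cis. That is the normal E outcome for an α-alkyl phosphonoacetate and the geometry a ten-membered ring accommodates best, and the Z C2=C3 olefin pre-folds the chain.

Step 11
Reactants: 16 ethyl (1E,5Z,8S)-5-methyl-8-(propan-2-yl)cyclodeca-1,5-diene-1-carboxylate
Product: 17 (1E,5Z,8S)-5-methyl-8-(propan-2-yl)cyclodeca-1,5-diene-1-carboxylic acid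
Conditions: LiOH·H2O, THF/MeOH/H2O, 40 °C; then dilute aq. HCl to pH 4
Reagents that add atoms: lithium hydroxide, [Li+].[OH-]
Why: Saponification by acyl-oxygen cleavage of the conjugated ester; the mild base should not move the C6=C7 double bond out of conjugation.

Step 12
Reactants: 17 (1E,5Z,8S)-5-methyl-8-(propan-2-yl)cyclodeca-1,5-diene-1-carboxylic acid
Product: 20 (1E,5Z,7R,8S,9R)-7,9-dihydroxy-5-methyl-8-(propan-2-yl)cyclodeca-1,5-diene-1-carboxylic acid (kept as its potassium salt), via C9-hydroxy acid 18 (not isolated), via C1-hydroxy acid 19 (not isolated)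
Conditions: resting E. coli cells co-expressing two evolved CYP102A1 variants (hydroxylase A for C1-H, hydroxylase B for C9-H) and glucose dehydrogenase; 17 (2 mM, potassium salt), D-glucose, NADP+ (cat.), air, potassium phosphate buffer pH 8.0, 25 °C; adsorption on polystyrene resin, elution and lyophilisation at pH 8
Reagents that add atoms: dioxygen, O=O
Why: Proposed new method: each heme-thiolate monooxygenase reduces O2 with two electrons from NADPH to the ferryl-oxo porphyrin radical cation (formally tetravalent iron), which abstracts one hydrogen atom from the bound acid and returns hydroxyl to the carbon radical (oxygen rebound) with retention, so only the C1-O and C9-O bonds form and no ring closes. The closest known reaction type is the pair of P450 hydroxylations that oxidise germacrene A acid at the allylic and the non-allylic ring carbon next to its branch-bearing carbon in sesquiterpene lactone biosynthesis, together with laboratory-evolved CYP102A1 variants that hydroxylate terpenoids. C1 (R) is set by hydroxylase A, whose pocket must present to the oxo ligand the C1-H that lies cis to the isopropyl group; C9 (R) is set by hydroxylase B, which must present the C9-H trans to the isopropyl group, so the diol is anti. The step needs site selectivity for C1 and C9 over the allylic C4, C5 and C8 methylenes, the C3 methyl group and both olefins; it is to be secured by a salt bridge from the C7 carboxylate to Arg47/Tyr51 at the channel entrance and by seating the C10 isopropyl group in a pocket reshaped by saturation mutagenesis (positions 75, 78, 82, 87, 263, 328, 330), with LC-MS screening on 17 and 18. Hydroxylase B is evolved on 17 and hydroxylase A on 17 and 18, so either order of oxidation converges on 20, and pH 8 keeps the product as the carboxylate so that the C9 hydroxyl cannot lactonise onto C7.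

Step 13
Reactants: 20 (1E,5Z,7R,8S,9R)-7,9-dihydroxy-5-methyl-8-(propan-2-yl)cyclodeca-1,5-diene-1-carboxylic acid (potassium salt)
Product: 23 (1E,5Z,7R,8S,9R)-7,9-bis(acetyloxy)-5-methyl-8-(propan-2-yl)cyclodeca-1,5-diene-1-carboxylic acid, via silyl ester 21 (not isolated), via diacetate silyl ester 22 (not isolated)
Conditions: iPr3SiCl (1.1 equiv), DMF, 0 °C; then Ac2O, pyridine, DMAP (cat.), 0 to 20 °C; then HF·pyridine, THF, 0 °C
Reagents that add atoms: acetic anhydride, CC(=O)OC(C)=O; chlorotri(propan-2-yl)silane, CC(C)[Si](Cl)(C(C)C)C(C)C (silicon stays only in 21 and 22)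
Why: Transient silyl ester protection, DMAP-catalysed acyl transfer and fluoride desilylation: the carboxylate is silylated on oxygen and is never turned into an acyl donor, so both hydroxyls should be acetylated before the C9 oxygen can close the γ-lactone, and no stereocentre is touched.

**Compound list**

1 | (S)-(-)-limonene, (4S)-1-methyl-4-(prop-1-en-2-yl)cyclohex-1-ene | CC1=CC[C@@H](C(C)=C)CC1 | starting material
2 | (4S)-1-methyl-4-(propan-2-yl)cyclohex-1-ene | CC1=CC[C@@H](C(C)C)CC1 | intermediate
3 | ozonide of 2, 1-methyl-4-(propan-2-yl)-7,8,9-trioxabicyclo[4.2.1]nonane (bridgeheads as formed) | CC12CC[C@H](C(C)C)CC(OO1)O2 | intermediate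
4 | (3S)-6-oxo-3-(propan-2-yl)heptanal | O=CC[C@@H](C(C)C)CCC(C)=O | intermediate
5 | ethyl 2-[bis(2,2,2-trifluoroethoxy)phosphoryl]propanoate | CCOC(=O)C(C)P(=O)(OCC(F)(F)F)OCC(F)(F)F | starting material
6 | ethyl (2Z,5S)-2-methyl-8-oxo-5-(propan-2-yl)non-2-enoate | CCOC(=O)/C(C)=C\C[C@@H](C(C)C)CCC(C)=O | intermediate
7 | ethyl (2Z,5R)-7-(acetyloxy)-2-methyl-5-(propan-2-yl)hept-2-enoate | CCOC(=O)/C(C)=C\C[C@@H](C(C)C)CCOC(C)=O | intermediate
8 | (2Z,5R)-2-methyl-5-(propan-2-yl)hept-2-ene-1,7-diol | OC/C(C)=C\C[C@@H](C(C)C)CCO | intermediate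
9 | (2Z,5R)-1,7-dichloro-2-methyl-5-(propan-2-yl)hept-2-ene | ClC/C(C)=C\C[C@@H](C(C)C)CCCl | intermediate
10 | (1,3-dioxolan-2-ylmethyl)magnesium bromide | Br[Mg]CC1OCCO1 | starting material
11 | 2-[(3Z,6R)-8-chloro-3-methyl-6-(propan-2-yl)oct-3-en-1-yl]-1,3-dioxolane | O1CCOC1CC/C(C)=C\C[C@@H](C(C)C)CCCl | intermediate
12 | triethyl phosphonoacetate, ethyl 2-(diethoxyphosphoryl)acetate | CCOC(=O)CP(=O)(OCC)OCC | starting material
13 | 2-[(3Z,6R)-8-iodo-3-methyl-6-(propan-2-yl)oct-3-en-1-yl]-1,3-dioxolane | O1CCOC1CC/C(C)=C\C[C@@H](C(C)C)CCI | intermediate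
14 | ethyl (5S,7Z)-2-(diethoxyphosphoryl)-10-(1,3-dioxolan-2-yl)-8-methyl-5-(propan-2-yl)dec-7-enoate (C2 epimers) | O1CCOC1CC/C(C)=C\C[C@@H](C(C)C)CCC(C(=O)OCC)P(=O)(OCC)OCC | intermediate
15 | ethyl (5S,7Z)-2-(diethoxyphosphoryl)-8-methyl-11-oxo-5-(propan-2-yl)undec-7-enoate (C2 epimers) | O=CCC/C(C)=C\C[C@@H](C(C)C)CCC(C(=O)OCC)P(=O)(OCC)OCC | intermediate
16 | ethyl (1E,5Z,8S)-5-methyl-8-(propan-2-yl)cyclodeca-1,5-diene-1-carboxylate | C1/C=C(/C)CC/C=C(/C(=O)OCC)CC[C@@H]1C(C)C | intermediate
17 | deoxy acid, (1E,5Z,8S)-5-methyl-8-(propan-2-yl)cyclodeca-1,5-diene-1-carboxylic acid | C1/C=C(/C)CC/C=C(/C(=O)O)CC[C@@H]1C(C)C | intermediate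
18 | C9-hydroxy acid, (1E,5Z,8S,9R)-9-hydroxy-5-methyl-8-(propan-2-yl)cyclodeca-1,5-diene-1-carboxylic acid | C1/C=C(/C)CC/C=C(/C(=O)O)C[C@@H](O)[C@@H]1C(C)C | intermediate
19 | C1-hydroxy acid, (1E,5Z,7S,8R)-7-hydroxy-5-methyl-8-(propan-2-yl)cyclodeca-1,5-diene-1-carboxylic acid (same spatial arrangement as in 20) | O[C@@H]1/C=C(/C)CC/C=C(/C(=O)O)CC[C@@H]1C(C)C | intermediate
20 | diol acid, (1E,5Z,7R,8S,9R)-7,9-dihydroxy-5-methyl-8-(propan-2-yl)cyclodeca-1,5-diene-1-carboxylic acid (handled as its potassium salt) | O[C@@H]1/C=C(/C)CC/C=C(/C(=O)O)C[C@@H](O)[C@@H]1C(C)C | intermediate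
21 | tri(propan-2-yl)silyl (1E,5Z,7R,8S,9R)-7,9-dihydroxy-5-methyl-8-(propan-2-yl)cyclodeca-1,5-diene-1-carboxylate | O[C@@H]1/C=C(/C)CC/C=C(/C(=O)O[Si](C(C)C)(C(C)C)C(C)C)C[C@@H](O)[C@@H]1C(C)C | intermediate
22 | tri(propan-2-yl)silyl (1E,5Z,7R,8S,9R)-7,9-bis(acetyloxy)-5-methyl-8-(propan-2-yl)cyclodeca-1,5-diene-1-carboxylate | CC(=O)O[C@@H]1/C=C(/C)CC/C=C(/C(=O)O[Si](C(C)C)(C(C)C)C(C)C)C[C@@H](OC(C)=O)[C@@H]1C(C)C | intermediate
23 | CNP0172943.1, (1E,5Z,7R,8S,9R)-7,9-bis(acetyloxy)-5-methyl-8-(propan-2-yl)cyclodeca-1,5-diene-1-carboxylic acid | CC(=O)O[C@@H]1/C=C(/C)CC/C=C(/C(=O)O)C[C@@H](OC(C)=O)[C@@H]1C(C)C | target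

**Count**

Total steps: 13. Longest linear sequence: 13 steps, from 1 to 23 (the route is fully linear; 5, 10 and 12 are bought).

**Steps most likely to fail**

1. Step 12. No variant may reach both positions. Oxygen may go into the more reactive allylic C4, C5 or C8 methylenes or across C2=C3 as an epoxide. Hydroxyl may be delivered to the wrong face. The allylic C1 alcohol may be oxidised further to the enone, and the γ-hydroxy acid may lactonise during isolation.

   Fallback, with known reactions only: both C-O bonds are built by aldol addition and directed reduction before the ring is closed. It sets out from 12 and comes back to the route at 20.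
   - Allylation of 12 (NaH, allyl bromide, THF) should give ethyl 2-(diethoxyphosphoryl)pent-4-enoate F1.
   - Ozonolysis (O3, CH2Cl2, -78 °C; Me2S) should give ethyl 2-(diethoxyphosphoryl)-4-oxobutanoate F2.
   - An Evans syn aldol addition of the dibutylboron enolate of commercial (4S)-4-benzyl-3-(3-methylbutanoyl)-1,3-oxazolidin-2-one (Bu2BOTf, iPr2NEt, CH2Cl2, -78 °C) to F2 should set C10 and C9 in the imide aldol adduct F3.
   - Me3Al with MeNH(OMe)·HCl should turn F3 into the Weinreb amide F4.
   - An excess of the lithium acetylide of 5,5-dimethoxypent-1-yne (n-BuLi, THF, -78 to -20 °C) should give the ynone F5.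
   - Syn conjugate addition of Me2CuLi (THF, -78 °C, cold quench) should give the Z enone F6, with C1 cis to C4.
   - Hydroxyl-directed reduction with Me4NBH(OAc)3 (MeCN/AcOH, -30 °C) delivers hydride from the C9 alkoxyborohydride and should give the 1,3-anti diol F7, which sets C1.
   - Pyridinium tosylate in wet acetone should unmask the aldehyde and close the C9-O lactone to the phosphono lactone aldehyde F8.
   - LiCl and DBU in MeCN at high dilution (intramolecular Horner-Wadsworth-Emmons) should give the ring-fused hydroxy α-alkylidene lactone F9.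
   - KOH in aqueous THF opens the lactone to the potassium salt of 20, which enters step 13.

2. Step 10. Intermolecular olefination to dimers and oligomers may outrun closure of the medium ring, and the enolisable aldehyde may self-condense under base.

   Fallback: the ring is closed by enolate C-alkylation at C7-C8, not by olefination at C6=C7. It sets out from 9 and comes back at 16.
   - The dianion of ethyl acetoacetate (NaH, then n-BuLi, THF, 0 °C) should alkylate the allylic chloride of 9 through its terminal carbon, leaving the alkyl chloride untouched, to give the chloro β-keto ester F10.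
   - Cs2CO3 and NaI in MeCN at high dilution (60 °C) should close the ten-membered ring by intramolecular C-alkylation to the cyclic β-keto ester F11.
   - NaBH4 in EtOH should give the β-hydroxy ester F12.
   - Mesylation (MsCl, Et3N) should give the mesylate F13, and elimination with DBU should give the conjugated ring-cis enoate 16.

3. Step 7. Transmetallation of the β-alkoxy Grignard reagent may be slow, the nucleophile may attack C2 (SN2') in place of C4, and the Z geometry may be lost through isomerisation of the allylcopper intermediate.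

   Fallback: aza-enolate alkylation in place of cross-coupling. It sets out from 9 and comes back at 11.
   - The lithium aza-enolate of acetaldehyde N,N-dimethylhydrazone (LiN(iPr)2, THF, -78 to 0 °C) should displace the allylic chloride of 9 by SN2 to give the hydrazone F14.
   - Two-phase hydrolysis with aqueous oxalic acid should release the aldehyde F15.
   - Ethylene glycol with TsOH (cat.) and azeotropic removal of water should give 11.

**Further compounds**

F1 | step 12 | ethyl 2-(diethoxyphosphoryl)pent-4-enoate | CCOC(=O)C(CC=C)P(=O)(OCC)OCC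
F2 | step 12 | ethyl 2-(diethoxyphosphoryl)-4-oxobutanoate | CCOC(=O)C(CC=O)P(=O)(OCC)OCC
F3 | step 12 | ethyl (4R,5S)-5-[(4S)-4-benzyl-2-oxo-1,3-oxazolidine-3-carbonyl]-2-(diethoxyphosphoryl)-4-hydroxy-6-methylheptanoate (C2 epimers) | CCOC(=O)C(P(=O)(OCC)OCC)C[C@@H](O)[C@@H](C(=O)N1C(=O)OC[C@@H]1Cc2ccccc2)C(C)C
F4 | step 12 | ethyl (4R,5S)-2-(diethoxyphosphoryl)-4-hydroxy-5-[methoxy(methyl)carbamoyl]-6-methylheptanoate (C2 epimers) | CCOC(=O)C(P(=O)(OCC)OCC)C[C@@H](O)[C@@H](C(=O)N(C)OC)C(C)C
F5 | step 12 | ethyl (4R,5S)-2-(diethoxyphosphoryl)-4-hydroxy-11,11-dimethoxy-6-oxo-5-(propan-2-yl)undec-7-ynoate (C2 epimers) | CCOC(=O)C(P(=O)(OCC)OCC)C[C@@H](O)[C@@H](C(=O)C#CCCC(OC)OC)C(C)C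
F6 | step 12 | ethyl (4R,5S,7Z)-2-(diethoxyphosphoryl)-4-hydroxy-11,11-dimethoxy-8-methyl-6-oxo-5-(propan-2-yl)undec-7-enoate (C2 epimers) | CCOC(=O)C(P(=O)(OCC)OCC)C[C@@H](O)[C@@H](C(=O)/C=C(/C)CCC(OC)OC)C(C)C
F7 | step 12 | ethyl (4R,5S,6R,7Z)-2-(diethoxyphosphoryl)-4,6-dihydroxy-11,11-dimethoxy-8-methyl-5-(propan-2-yl)undec-7-enoate (C2 epimers) | CCOC(=O)C(P(=O)(OCC)OCC)C[C@@H](O)[C@@H]([C@H](O)/C=C(/C)CCC(OC)OC)C(C)C
F8 | step 12 | phosphono lactone aldehyde: C6 aldehyde, Z C2=C3, free C1 hydroxyl, C9-O γ-lactone carrying the diethoxyphosphoryl group on C7 (route locants; C1, C9, C10 arranged as in 20; C7 epimers) | O=CCC/C(C)=C\[C@@H](O)[C@@H](C(C)C)[C@H]1CC(P(=O)(OCC)OCC)C(=O)O1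
F9 | step 12 | γ-lactone of 20 between the C7 carboxyl group and the C9 oxygen, C1 hydroxyl free (route locants) | O[C@@H]1/C=C(/C)CC/C=C2/C(=O)O[C@H](C2)[C@@H]1C(C)C
F10 | step 10 | ethyl (6Z,9R)-11-chloro-6-methyl-3-oxo-9-(propan-2-yl)undec-6-enoate | CCOC(=O)CC(=O)CC/C(C)=C\C[C@@H](C(C)C)CCCl
F11 | step 10 | ethyl (5Z,8S)-5-methyl-2-oxo-8-(propan-2-yl)cyclodec-5-ene-1-carboxylate (C1 epimers) | C1/C=C(/C)CCC(=O)C(C(=O)OCC)CC[C@@H]1C(C)C
F12 | step 10 | ethyl (5Z,8S)-2-hydroxy-5-methyl-8-(propan-2-yl)cyclodec-5-ene-1-carboxylate (diastereomers at C1 and C2) | C1/C=C(/C)CCC(O)C(C(=O)OCC)CC[C@@H]1C(C)C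
F13 | step 10 | ethyl (5Z,8S)-2-(methanesulfonyloxy)-5-methyl-8-(propan-2-yl)cyclodec-5-ene-1-carboxylate (diastereomers at C1 and C2) | C1/C=C(/C)CCC(OS(C)(=O)=O)C(C(=O)OCC)CC[C@@H]1C(C)C
F14 | step 7 | (4Z,7R)-9-chloro-4-methyl-7-(propan-2-yl)non-4-enal N,N-dimethylhydrazone | CN(C)N=CCC/C(C)=C\C[C@@H](C(C)C)CCCl
F15 | step 7 | (4Z,7R)-9-chloro-4-methyl-7-(propan-2-yl)non-4-enal | O=CCC/C(C)=C\C[C@@H](C(C)C)CCCl
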